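**Strategy.** Atoms are numbered in the order of the target SMILES. Everything rests on disconnecting the cyclohexane-1,4-dione ring C6–C7–C9–C10–C11–C13, cis-fused through C6 and C13 to the indane, into the C6=C13 double bond of an indenone and a four-carbon enediol. One [2+2] photocycloaddition of indenone 5 with 1,2-bis(trimethylsilyloxy)cyclobutene forms C6–C7 and C11–C13, quaternary C6 and the cis fusion; periodate cleavage of the strained C7–C11 bond later opens the bicyclo[2.2.0]hexane to the dione. The precursor is achiral 4,7-dimethoxyinden-1-one carrying a tert-butyldiphenylsilyl-protected 2-hydroxyethyl chain on C6; the racemic adduct is resolved at C18 as a camphanate.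

Key step: step 3

Remark on the chemistry: step 3 is run without a chiral additive, because a Lewis acid able to bind the hindered, peri-methoxylated carbonyl would also start Mukaiyama–Michael addition of the bis(silyl enol ether). Compounds 7, 8 and 9 are therefore racemic (their SMILES show the enantiomer that is carried on), and the antipode is removed in step 5.

Remark on the chemistry: the C18 hydroxyl is drawn syn to C7 (hydride attack opposite the fully substituted C7); this centre is ionised in step 11, so its configuration does not reach the target.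

Step 1
Reactants: 1 4,7-dimethoxyindan-1-one; 2 tert-butyl(2-iodoethoxy)diphenylsilane
Product: 3 2-[2-(tert-butyldiphenylsilyloxy)ethyl]-4,7-dimethoxyindan-1-one (racemic)
Conditions: LiN(i-Pr)2, THF, −78 °C; then 2, DMPU, −78 → 0 °C
Reagents that add atoms: none
Why: Kinetic lithium enolate alkylation (SN2) at the only enolisable carbon (C6) with a primary iodide, DMPU raising the enolate reactivity; the C6 centre formed is racemic and becomes sp2 in step 2.

Step 2
Reactants: 3 alkylated indanone
Product: 5 2-[2-(tert-butyldiphenylsilyloxy)ethyl]-4,7-dimethoxyinden-1-one, via 3-bromoindanone 4 (not isolated)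
Conditions: N-bromosuccinimide, AIBN (cat.), PhCF3, 80 °C; then Et3N, CH2Cl2, 0 → 25 °C
Reagents that add atoms: none
Why: Wohl–Ziegler bromination of the benzylic C13–H followed by amine-mediated E1cB dehydrobromination can only place the double bond between C6 and C13, which avoids the endo/exo ambiguity of an α-selenoxide elimination.

Step 3
Reactants: 5 indenone; 6 1,2-bis(trimethylsilyloxy)cyclobutene
Product: 7 racemic cis-anti-cis photoadduct (indan-1-one cis-fused at C6–C13 to a bis(trimethylsilyloxy)bicyclo[2.2.0]hexane)
Conditions: hν (366 nm, Pyrex), 6 (8 equiv), degassed CH2Cl2, −20 °C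
Reagents that add atoms: none
Why: Excitation and intersystem crossing give the indenone triplet, which bonds to the electron-rich cyclobutene to form a triplet 1,4-biradical that closes after spin inversion, so C6–C7 and C11–C13 form stepwise; the closest known reaction type is the [2+2] photocycloaddition of cyclic enones with 1,2-bis(trimethylsilyloxy)cyclobutene, and indenones are established enone partners in such photocycloadditions. The one ring that closes is the central cyclobutane C6–C7–C11–C13, by biradical recombination (formal [2π+2π]), inside a bicyclo[2.2.0]hexane. C6 and C13 are cis because a five-membered enone cannot carry a trans-fused cyclobutane, C7 and C11 are cis because the cyclobutene is ring-locked, and the anti placement of the outer four-membered ring follows from approach with its CH2CH2 edge turned away from the arene; this last point is not critical because C7 and C11 lose their configuration in step 6. The step needs chemoselectivity over indenone photodimerisation, which the C6 alkyl group (slower dimerisation), the excess of the symmetric alkene (no regiochemical issue) and the photostable silyl ethers should secure. Absolute facial selectivity is deliberately not asked of this step, since the two faces of the planar indenone are enantiotopic and the racemate is resolved at step 5.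

Step 4
Reactants: 7 photoadduct
Product: 9 triol (C18–OH, cis-C7,C11-diol; racemic), via C18 alcohol bis(trimethylsilyl) ether 8 (not isolated)
Conditions: LiBH4, THF, 0 → 25 °C; then MeOH, K2CO3, 25 °C
Reagents that add atoms: none
Why: Aprotic hydride reduction of the only carbonyl from the face opposite C7, then base-catalysed methanolysis of the two tertiary trimethylsilyl ethers; C18 must be reduced first because a free C7 alkoxide beside a C18 ketone would open the cyclobutane by retro-aldol (de Mayo) fragmentation, and the tert-butyldiphenylsilyl ether is stable to K2CO3 in methanol.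

Step 5
Reactants: 9 racemic triol
Product: 10 C18 (1S)-camphanate of the triol enantiomer with the C6/C13 configuration of the target (single diastereomer)
Conditions: (1S)-(−)-camphanic chloride, pyridine, DMAP (cat.), CH2Cl2, 0 → 25 °C; separation of the two diastereomers on silica or by crystallisation
Reagents that add atoms: (1S)-(−)-camphanic chloride, CC1(C)[C@@]2(C)CC[C@@]1(OC2=O)C(Cl)=O
Why: Selective acylation of the secondary alcohol beside two tertiary cyclobutanols gives two diastereomeric esters that should be separable (classical resolution through covalent diastereomers), which fixes the absolute configuration at C6 and C13; the camphanate, having no α-hydrogen, then serves as base-stable protecting group and latent leaving group at C18.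

Step 6
Reactants: 10 camphanate diol
Product: 11 cyclohexane-1,4-dione (C7=O, C11=O) cis-fused at C6–C13 to the indane, C18 camphanate
Conditions: NaIO4, THF/H2O, 25 °C
Reagents that add atoms: none
Why: Periodate glycol cleavage (Malaprade reaction) of the cis, strained ditertiary diol cuts C7–C11 with strain release and unveils the 1,4-dione; quaternary C6 blocks aromatisation and the C18 ester blocks retro-aldol opening.

Step 7
Reactants: 12 prop-2-yn-1-ol
Product: 14 (Z)-3-iodo-2-methylprop-2-en-1-ol, via alkenylmagnesium alkoxide 13 (not isolated)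
Conditions: MeMgBr (2.5 equiv), CuI (10 mol %), THF, −10 → 25 °C; then iodine, −78 → 0 °C
Reagents that add atoms: methylmagnesium bromide, C[Mg]Br; iodine, I-I
Why: Copper-catalysed anti-carbomagnesiation of the propargylic alkoxide delivers methyl to the internal carbon and magnesium, chelated by the alkoxide, to the terminal carbon cis to CH2O; iodinolysis occurs with retention and gives the Z iodide.

Step 8
Reactants: 14 (Z)-iodo alcohol
Product: 16 (Z)-2-methyl-3-(trimethylsilyl)prop-2-en-1-ol, via O-silyl ether 15 (not isolated)
Conditions: n-BuLi (1 equiv), then t-BuLi (2 equiv), Et2O, −78 °C; Me3SiCl (2.5 equiv), −78 → 0 °C; then K2CO3, MeOH, 0 °C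
Reagents that add atoms: chlorotrimethylsilane, C[Si](C)(C)Cl
Why: Iodine–lithium exchange on the lithium alkoxide and trapping with Me3SiCl proceed with retention of the alkene geometry, and mild methanolysis removes only the O-silyl group.

Step 9
Reactants: 16 (Z)-silyl alcohol
Product: 17 (Z)-(3-bromo-2-methylprop-1-en-1-yl)trimethylsilane
Conditions: CBr4, PPh3, CH2Cl2, 0 °C
Reagents that add atoms: carbon tetrabromide, BrC(Br)(Br)Br
Why: Appel bromination of the allylic alcohol under neutral conditions, which avoid protodesilylation and allylic transposition.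

Step 10
Reactants: 11 dione; 17 (Z)-silylallyl bromide
Product: 18 C13-alkylated dione (silylallyl group on C13 syn to the C5 chain, dione ring cis-fused)
Conditions: NaH, THF/DMF, 0 °C; then 17, 0 → 25 °C
Reagents that add atoms: none
Why: Enolate alkylation: the thermodynamic, arene-conjugated C11=C13 sodium enolate is C-alkylated by the reactive allylic bromide on the face that keeps the six-membered ring cis-fused to the planar indane (a trans fusion being highly strained), which makes C13 quaternary with C14 syn to the C5 chain.

Step 11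
Reactants: 18 alkylated dione
Product: 19 bridged tetracycle (ring C6–C13–C14–C15–C17–C18 closed, C15=C17, methyl on C15)
Conditions: Me3SiOTf (1.2 equiv), 2,6-di-tert-butyl-4-methylpyridine (0.2 equiv), CH2Cl2, −78 → −20 °C
Reagents that add atoms: none
Why: Vinylsilane-terminated cation cyclisation: Me3SiOTf ionises the o-methoxybenzylic ester, the C18 cation is attacked from the face of the C14 tether by the silicon-bearing carbon C17 of the Z vinylsilane (ipso substitution with retention, β-silyl stabilisation), which closes the six-membered ring, fixes H18 and places the double bond at C15=C17 only; the bulky, weakly basic silyl ether and the ketones should not trap the cation irreversibly.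

Step 12
Reactants: 19 bridged tetracycle
Product: 20 primary alcohol (2-hydroxyethyl on C6)
Conditions: Bu4NF, AcOH, THF, 25 °C
Reagents that add atoms: none
Why: Fluoride-induced desilylation, buffered with acetic acid so that the diketone is not enolised.

Step 13
Reactants: 20 primary alcohol
Product: 21 aldehyde (CH2CHO on C6)
Conditions: Dess–Martin periodinane, NaHCO3, CH2Cl2, 0 → 25 °C
Reagents that add atoms: none
Why: Dess–Martin oxidation of the primary alcohol under buffered, non-enolising conditions (a lactol form with the C7 ketone would react through its open form).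

Step 14
Reactants: 21 aldehyde
Product: 22 allylsilane (CH2–CH=C(CH3)CH2SiMe3 on C6, E/Z mixture)
Conditions: EtPPh3Br, n-BuLi, THF, 0 °C; ICH2SiMe3, 25 °C; n-BuLi, −78 °C; then 21, −78 → 25 °C
Reagents that add atoms: ethyltriphenylphosphonium bromide, CC[P+](c1ccccc1)(c1ccccc1)c1ccccc1.[Br-]; (iodomethyl)trimethylsilane, C[Si](C)(C)CI
Why: Wittig olefination with the β-silyl ylide generated in the flask converts the aldehyde, which reacts far faster than the two hindered ketones at −78 °C, into the trisubstituted allylsilane; its E/Z composition is irrelevant because C2 becomes sp2 again in step 16.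

Step 15
Reactants: 22 allylsilane
Product: 24 ene-1,4-dione (C9=C10), via α-phenylselanyl diketone 23 (not isolated)
Conditions: LiN(SiMe3)2, THF, −78 °C; PhSeCl (1.0 equiv); then mCPBA, CH2Cl2, −78 °C; i-Pr2NH, −78 → 25 °C
Reagents that add atoms: none
Why: α-Selenenylation of the lithium enolate followed by selenoxide syn-elimination introduces the C9=C10 double bond; both regioisomeric enolates converge on the same ene-1,4-dione, and oxidation at −78 °C with amine scavenging spares the electron-rich alkenes.

Step 16
Reactants: 24 ene-1,4-dione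
Product: 25 dimethyl ether of the target (ring C4–C5–C6–C7–C9 closed, isopropenyl on C4 exo)
Conditions: TiCl4 (1.2 equiv), CH2Cl2, −78 °C
Reagents that add atoms: none
Why: Intramolecular Hosomi–Sakurai conjugate allylation: γ-carbon C4 of the allylsilane adds to C9 of the TiCl4-activated enedione (5-exo closure, C9 fixed by the tether), and the open antiperiplanar transition state, which turns the substituted C2 terminus away from the C10–C11–C13 bridge and needs no hydrogen transfer to C10, should set C4 with the isopropenyl group exo, trans to C10, whereas a concerted ene reaction of a prenyl group would place it cis.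

Step 17
Reactants: 25 dimethyl ether
Product: 27 target hydroquinone CNP0287617.1, via quinone 26 (not isolated)
Conditions: (NH4)2Ce(NO3)6, MeCN/H2O, 0 °C; then Na2S2O4, EtOAc/H2O, 25 °C, under argon
Reagents that add atoms: water, O
Why: Oxidative demethylation of the 1,4-dimethoxyarene by (NH4)2Ce(NO3)6 gives the p-quinone (C18 is a bridgehead, so no quinone methide can form), and dithionite reduction then gives the hydroquinone without touching the alkenes or ketones.

**Compound list**

1 | 4,7-dimethoxyindan-1-one | COc1ccc(OC)c2c1C(=O)CC2 | starting material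
2 | tert-butyl(2-iodoethoxy)diphenylsilane | CC(C)(C)[Si](OCCI)(c1ccccc1)c1ccccc1 | starting material
3 | 2-[2-(tert-butyldiphenylsilyloxy)ethyl]-4,7-dimethoxyindan-1-one (racemic) | COc1ccc(OC)c2c1C(=O)C(CCO[Si](c1ccccc1)(c1ccccc1)C(C)(C)C)C2 | intermediate
4 | 3-bromo-2-[2-(tert-butyldiphenylsilyloxy)ethyl]-4,7-dimethoxyindan-1-one (diastereomer mixture, not isolated) | COc1ccc(OC)c2c1C(=O)C(CCO[Si](c1ccccc1)(c1ccccc1)C(C)(C)C)C2Br | intermediate
5 | 2-[2-(tert-butyldiphenylsilyloxy)ethyl]-4,7-dimethoxyinden-1-one | COc1ccc(OC)c2c1C(=O)C(CCO[Si](c1ccccc1)(c1ccccc1)C(C)(C)C)=C2 | intermediate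
6 | 1,2-bis(trimethylsilyloxy)cyclobutene | C[Si](C)(C)OC1=C(O[Si](C)(C)C)CC1 | starting material
7 | racemic cis-anti-cis photoadduct: indan-1-one (C18=O) cis-fused at C6–C13 to a bicyclo[2.2.0]hexane, Me3SiO on C7 and C11 on the indane side, C9H2–C10H2 on the far side, silyloxyethyl chain on C6 | CC(C)(C)[Si](c1ccccc1)(c1ccccc1)OCC[C@@]23[C@@]4(O[Si](C)(C)C)CC[C@@]4(O[Si](C)(C)C)[C@@H]2c2c(OC)ccc(OC)c2C3=O | intermediate
8 | C18 alcohol of 7, OH syn to C7 (racemic, not isolated) | CC(C)(C)[Si](c1ccccc1)(c1ccccc1)OCC[C@@]23[C@@]4(O[Si](C)(C)C)CC[C@@]4(O[Si](C)(C)C)[C@@H]2c2c(OC)ccc(OC)c2[C@@H]3O | intermediate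
9 | triol: 8 without the two Me3Si groups (racemic) | CC(C)(C)[Si](c1ccccc1)(c1ccccc1)OCC[C@@]23[C@@]4(O)CC[C@@]4(O)[C@@H]2c2c(OC)ccc(OC)c2[C@@H]3O | intermediate
10 | C18 (1S)-camphanate of the triol, single diastereomer with the C6/C13 configuration of the target | CC(C)(C)[Si](c1ccccc1)(c1ccccc1)OCC[C@@]23[C@@]4(O)CC[C@@]4(O)[C@@H]2c2c(OC)ccc(OC)c2[C@@H]3OC(=O)[C@@]12CC[C@@](C)(C(=O)O1)C2(C)C | intermediate
11 | cyclohexane-1,4-dione (C7=O, C11=O) cis-fused at C6–C13 to the indane, H on C13, C18 camphanate, silyloxyethyl chain on C6 | CC(C)(C)[Si](c1ccccc1)(c1ccccc1)OCC[C@@]23C(=O)CCC(=O)[C@@H]2c2c(OC)ccc(OC)c2[C@@H]3OC(=O)[C@@]12CC[C@@](C)(C(=O)O1)C2(C)C | intermediate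
12 | prop-2-yn-1-ol | C#CCO | starting material
13 | bromomagnesium (Z)-3-(bromomagnesio)-2-methylprop-2-en-1-olate (not isolated) | CC(/CO[Mg]Br)=C/[Mg]Br | intermediate
14 | (Z)-3-iodo-2-methylprop-2-en-1-ol | CC(/CO)=C/I | intermediate
15 | (Z)-trimethyl{[2-methyl-3-(trimethylsilyl)prop-2-en-1-yl]oxy}silane (not isolated) | CC(/CO[Si](C)(C)C)=C/[Si](C)(C)C | intermediate
16 | (Z)-2-methyl-3-(trimethylsilyl)prop-2-en-1-ol | CC(/CO)=C/[Si](C)(C)C | intermediate
17 | (Z)-(3-bromo-2-methylprop-1-en-1-yl)trimethylsilane | CC(/CBr)=C/[Si](C)(C)C | intermediate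
18 | 11 with quaternary C13 carrying the (Z)-2-methyl-3-(trimethylsilyl)allyl group (C14–C17) syn to the C5 chain, dione ring cis-fused | CC(C)(C)[Si](c1ccccc1)(c1ccccc1)OCC[C@@]23C(=O)CCC(=O)[C@]2(C/C(C)=C(/[H])[Si](C)(C)C)c2c(OC)ccc(OC)c2[C@@H]3OC(=O)[C@@]12CC[C@@](C)(C(=O)O1)C2(C)C | intermediate
19 | bridged tetracycle: C17–C18 closed, ring C6–C13–C14–C15–C17–C18 with C15=C17 and methyl on C15, bridge on the same indane face as the C5 chain, dione ring on the other face | CC(C)(C)[Si](c1ccccc1)(c1ccccc1)OCC[C@@]23C(=O)CCC(=O)[C@@]21CC(C)=C[C@@H]3c2c(OC)ccc(OC)c21 | intermediate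
20 | primary alcohol: 19 with free 2-hydroxyethyl on C6 | OCC[C@@]23C(=O)CCC(=O)[C@@]21CC(C)=C[C@@H]3c2c(OC)ccc(OC)c21 | intermediate
21 | aldehyde: CH2CHO on C6 | O=CC[C@@]23C(=O)CCC(=O)[C@@]21CC(C)=C[C@@H]3c2c(OC)ccc(OC)c21 | intermediate
22 | allylsilane: CH2–CH=C(CH3)CH2SiMe3 on C6 (E/Z mixture) | C[Si](C)(C)CC(C)=CC[C@@]23C(=O)CCC(=O)[C@@]21CC(C)=C[C@@H]3c2c(OC)ccc(OC)c21 | intermediate
23 | α-phenylselanyl diketone (C9 and C10 regioisomers, C9 isomer drawn; not isolated) | C[Si](C)(C)CC(C)=CC[C@@]23C(=O)C([Se]c4ccccc4)CC(=O)[C@@]21CC(C)=C[C@@H]3c2c(OC)ccc(OC)c21 | intermediate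
24 | ene-1,4-dione: 22 with C9=C10 | C[Si](C)(C)CC(C)=CC[C@@]23C(=O)C=CC(=O)[C@@]21CC(C)=C[C@@H]3c2c(OC)ccc(OC)c21 | intermediate
25 | dimethyl ether of the target: ring C4–C5–C6–C7–C9 closed, isopropenyl on C4 exo (trans to C10, cis to H9) | C=C(C)[C@H]1C[C@@]23C(=O)[C@@H]1CC(=O)[C@@]21CC(C)=C[C@@H]3c2c(OC)ccc(OC)c21 | intermediate
26 | p-quinone of 25 (not isolated) | C=C(C)[C@H]1C[C@@]23C(=O)[C@@H]1CC(=O)[C@@]21CC(C)=C[C@@H]3C2=C1C(=O)C=CC2=O | intermediate
27 | CNP0287617.1, the hydroquinone | C=C(C)[C@H]1C[C@@]23C(=O)[C@@H]1CC(=O)[C@@]21CC(C)=C[C@@H]3c2c(O)ccc(O)c21 | target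

**Step count.** Total: 17 steps (each telescoped operation counted once). Longest linear sequence: 14 steps (steps 1–6 and 10–17, from 1 to 27); steps 7–9 make bromide 17.

**Steps most likely to fail**

Step 3. Photodimerisation of the indenone or unproductive collapse of the biradical may outrun cross-addition to the tetrasubstituted alkene. In that case the same two bonds (C6–C7, C11–C13) would be made thermally from 5 by a Diels–Alder reaction with (E,E)-1,4-diacetoxybuta-1,3-diene (toluene, 110 °C), giving the racemic cis-fused cyclohexene diacetate F1. Hydrogenation (H2, Pd/C, EtOAc) would give the saturated diacetate F2, and NaBH4 (EtOH, 0 °C) the C18 alcohol F3. Camphanoylation and separation as in step 5 would give the single diastereomeric camphanate F4, and methanolysis of the two acetates (K2CO3, MeOH, 0 °C) the diol F5. Dess–Martin oxidation of both secondary alcohols would return to 11.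

Step 16. The allylsilane may add through the compact synclinal arrangement (wrong C4 epimer), close on C10, or lose silicon by protonation before it cyclises. C4 would then be set by reagent control from aldehyde 21. A Wittig reaction with isopropylidenetriphenylphosphorane would give the prenyl diketone F6. Shi epoxidation of the side-chain alkene (L-fructose-derived ketone, KHSO5) would give the (S)-epoxide F7. Base-mediated 5-exo opening of the epoxide by the C7 enolate through C9, with inversion at C4 (KOt-Bu, t-BuOH, 25 °C), would give the tertiary alcohol F8. Burgess dehydration to the isopropenyl group would return to 25.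

Step 10. C-alkylation at the congested C13, next to quaternary C6, may be slower than O-alkylation or alkylation at C10. Dione 11 would then be alkylated with the smaller propargyl bromide (NaH, THF/DMF) to the C13-propargyl dione F9. FeBr3 (CH2Cl2, 0 °C) would ionise the camphanate, and the terminal alkyne would close onto the C18 cation with bromide capture at C15 (halo-Prins-type alkyne cyclisation) to the bridged vinyl bromide F10. Suzuki–Miyaura methylation (trimethylboroxine, Pd(dppf)Cl2, K2CO3, dioxane/H2O, 90 °C) would return to 19.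

**Further compounds**

F1 | step 3 | Diels–Alder adduct: 7,11-diacetoxycyclohex-9-ene cis-fused at C6–C13 to the indan-1-one (racemic, C7/C11 configuration immaterial) | CC(C)(C)[Si](c1ccccc1)(c1ccccc1)OCC[C@@]23C(OC(C)=O)C=CC(OC(C)=O)[C@@H]2c2c(OC)ccc(OC)c2C3=O
F2 | step 3 | saturated diacetate (F1 with C9–C10 single bond) | CC(C)(C)[Si](c1ccccc1)(c1ccccc1)OCC[C@@]23C(OC(C)=O)CCC(OC(C)=O)[C@@H]2c2c(OC)ccc(OC)c2C3=O
F3 | step 3 | C18 alcohol of F2 | CC(C)(C)[Si](c1ccccc1)(c1ccccc1)OCC[C@@]23C(OC(C)=O)CCC(OC(C)=O)[C@@H]2c2c(OC)ccc(OC)c2[C@@H]3O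
F4 | step 3 | C18 (1S)-camphanate of F3, separated diastereomer | CC(C)(C)[Si](c1ccccc1)(c1ccccc1)OCC[C@@]23C(OC(C)=O)CCC(OC(C)=O)[C@@H]2c2c(OC)ccc(OC)c2[C@@H]3OC(=O)[C@@]12CC[C@@](C)(C(=O)O1)C2(C)C
F5 | step 3 | C7,C11-diol camphanate | CC(C)(C)[Si](c1ccccc1)(c1ccccc1)OCC[C@@]23C(O)CCC(O)[C@@H]2c2c(OC)ccc(OC)c2[C@@H]3OC(=O)[C@@]12CC[C@@](C)(C(=O)O1)C2(C)C
F6 | step 16 | prenyl diketone (CH2–CH=C(CH3)2 on C6) | CC(C)=CC[C@@]23C(=O)CCC(=O)[C@@]21CC(C)=C[C@@H]3c2c(OC)ccc(OC)c21
F7 | step 16 | (S)-epoxide of the side-chain alkene | CC1(C)O[C@H]1C[C@@]23C(=O)CCC(=O)[C@@]21CC(C)=C[C@@H]3c2c(OC)ccc(OC)c21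
F8 | step 16 | cyclised tertiary alcohol (2-hydroxyprop-2-yl on C4, exo) | CC(C)(O)[C@H]1C[C@@]23C(=O)[C@@H]1CC(=O)[C@@]21CC(C)=C[C@@H]3c2c(OC)ccc(OC)c21
F9 | step 10 | C13-propargyl dione camphanate | CC(C)(C)[Si](c1ccccc1)(c1ccccc1)OCC[C@@]23C(=O)CCC(=O)[C@]2(CC#C)c2c(OC)ccc(OC)c2[C@@H]3OC(=O)[C@@]12CC[C@@](C)(C(=O)O1)C2(C)C
F10 | step 10 | bridged vinyl bromide (Br on C15, C15=C17) | CC(C)(C)[Si](c1ccccc1)(c1ccccc1)OCC[C@@]23C(=O)CCC(=O)[C@@]21CC(Br)=C[C@@H]3c2c(OC)ccc(OC)c21
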